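Thursday's run holds twice the starting material of Tuesday's run at the same reagent, and it makes target faster, but by a factor well short of that.

| flask | starting material | reagent | time |
|---|---|---|---|
| Thursday's | 150 mM | 150 mM |  |
| Tuesday's | 75.0 mM | 150 mM |  |
| Monday's | 450 mM | 50.0 mM | 25 min |

- Thursday's run (time / min: [target] / mM): 1.9: 29.5; 5.8: 60.3; 11: 77.9; 17: 86.8; 25: 91.2
- Tuesday's run (time / min: [target] / mM): 1.9: 19.0; 5.8: 38.3; 11: 48.8; 17: 53.4; 25: 54.7

(readings scatter by 0.4 mM)

* the power of [starting material] that the first rate follows, about the charge of the Thursday's run; measure it at two percent of starting material made into target (one fixed amount of target, the same in the runs compared)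
* target in the Monday's run at 25 min, as a share of the starting material charged

- Overall: starting material + reagent -> target.
- Constant volume, constant temperature.
- Readings of a species count what is bound in complexes too.
- "The second partner" is reagent.
- An order is taken over about fifteen percent of the charge, up and down.

I compare two rates, the mean rates up to the first reading at 1.9 min: 15.5 mM min⁻¹ in Thursday's run and 10.0 mM min⁻¹ in Tuesday's run. These runs differ in starting material and not in reagent, and this reading is the earliest, so the ratio of the two rates speaks of starting material. Such a pair reads as a slope on logarithmic axes. That slope, 0.635, is the apparent order, the logarithm of the rate ratio over the logarithm of the charge ratio. It stays a reading, since the two runs have made different amounts of target by then and it spans the charges from 75.0 mM to 150 mM, but it is the order I commit to. In Monday's run reagent is the limiting reagent, 50.0 mM against 450 mM of starting material, so the one-to-one equation allows a share of 11.1%, and I expect a share under it.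

The forecast gives an order of 0.52 and a share of 10.2%. It takes its order from “saturation of a catalyst-like site”, and that order is lower than my 0.635.

The simulation gives an order of 0.61 and a share of 9.64%.

    starting material + reagent → target (0.6540 M⁻¹ min⁻¹)
    starting material + 2 reagent → target + reagent (10.32 M⁻² min⁻¹)
    starting material + reagent ⇌ idle substrate-reagent adduct, settled at all times (3.700 M⁻¹)
    starting material → decomposed substrate (0.06960 min⁻¹)

Starting material and reagent join fast into the idle substrate-reagent adduct, and this joining pulls the order down: about Thursday's charge it is 0.61 with the joining and 1.0 without it. I carry 0.635 to Tuesday's run. Thursday's rate of 19 mM min⁻¹, taken where two percent of Thursday's starting material have turned, scales to 12.5 mM min⁻¹ for Tuesday's charge, and the simulated rate of Tuesday's run at that same amount is 12 mM min⁻¹.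

(Readings and results are calculated for substances that don't exist; the scatter is artificial.)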